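**Retrosynthetic overview**
- Selaginellin ⇒ global desilylation, then cleavage of the bond between the quinone-methide carbon and the central arene: a hindered aryl chloride plus the N-tosylhydrazone of 4,4'-dihydroxybenzophenone. The ketone carbon is used as a nucleophilic diazo/Pd-carbene carbon and joined to the aryl-halide carbon, so two normally electrophilic carbons are coupled.
- Aryl chloride ⇒ silylation, ester reduction and Sonogashira coupling (C2–alkyne) of a 3-chloro-2-iodobenzoate with 4-ethynylphenol.
- Iodide ⇒ ester/chlorine-directed C2 magnesiation–iodination of methyl 3-chloro-4-arylbenzoate ⇒ bromine-selective Suzuki coupling of methyl 4-bromo-3-chlorobenzoate.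
- Rings: all four benzene rings are bought. The only ring generated is the cyclohexadienone of the quinone methide, formed last by dearomatisation of one phenol ring in the key step.

Assumption: the target SMILES has no stereocentre and no stereogenic double bond (the exocyclic C=C carries a symmetric dienone), so the compound is achiral and needs no enantiocontrol; 4-ethynylphenol and 4-(tert-butyldimethylsilyloxy)phenylboronic acid are taken as catalogue items. TBS = tert-butyldimethylsilyl.

**Step 1**
Reactants: 1 4,4'-dihydroxybenzophenone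
Product: 2 4,4'-dihydroxybenzophenone N-tosylhydrazone (N'-[bis(4-hydroxyphenyl)methylidene]-4-methylbenzenesulfonohydrazide)
Conditions: TsNHNH2 (1.2 equiv), cat. HCl, EtOH, reflux
Reagents that add atoms: p-toluenesulfonyl hydrazide, Cc1ccc(cc1)S(=O)(=O)NN
Why: acid-catalysed hydrazone condensation of a diaryl ketone, driven by crystallisation of the product; the ketone is symmetric, so there is no C=N isomer issue.

**Step 2**
Reactants: 3 methyl 4-bromo-3-chlorobenzoate; 4 4-(tert-butyldimethylsilyloxy)phenylboronic acid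
Product: 5 methyl 3-chloro-4-[4-(tert-butyldimethylsilyloxy)phenyl]benzoate
Conditions: Pd(PPh3)4 (3 mol%), 2 M aq Na2CO3, DME, 80 °C
Reagents that add atoms: none
Why: Suzuki–Miyaura coupling; Pd(PPh3)4 inserts into the ester-activated C–Br bond and leaves the C–Cl bond untouched.

**Step 3**
Reactants: 5 methyl 3-chloro-4-[4-(tert-butyldimethylsilyloxy)phenyl]benzoate
Product: 7 methyl 3-chloro-2-iodo-4-[4-(tert-butyldimethylsilyloxy)phenyl]benzoate, via arylmagnesium chloride 6 (not isolated)
Conditions: TMPMgCl·LiCl (1.3 equiv), THF, 0 °C; then I2, −20 °C → rt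
Reagents that add atoms: iodine, II; TMPMgCl·LiCl, CC1(C)CCCC(C)(C)N1[Mg]Cl.[Li+].[Cl-] (its MgCl stays only in intermediate 6)
Why: directed ortho-magnesiation with the Knochel–Hauser base at the most acidic C–H, flanked by the coordinating ester and the chlorine, followed by iodinolysis; the magnesium species tolerates the ester and does not eliminate to an aryne at 0 °C.

**Step 4**
Reactants: 7 methyl 3-chloro-2-iodo-4-[4-(tert-butyldimethylsilyloxy)phenyl]benzoate; 8 4-ethynylphenol
Product: 9 methyl 3-chloro-2-[(4-hydroxyphenyl)ethynyl]-4-[4-(tert-butyldimethylsilyloxy)phenyl]benzoate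
Conditions: PdCl2(PPh3)2 (3 mol%), CuI (5 mol%), Et3N/THF, degassed, 45 °C
Reagents that add atoms: none
Why: Sonogashira coupling at the ester-activated C–I bond; the aryl chloride is inert under these conditions and the free phenol is tolerated.

**Step 5**
Reactants: 9 methyl 3-chloro-2-[(4-hydroxyphenyl)ethynyl]-4-[4-(tert-butyldimethylsilyloxy)phenyl]benzoate
Product: 10 4-({2-chloro-6-(hydroxymethyl)-3-[4-(tert-butyldimethylsilyloxy)phenyl]phenyl}ethynyl)phenol
Conditions: DIBAL-H (3.5 equiv), CH2Cl2, −78 → 0 °C; aq Rochelle salt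
Reagents that add atoms: none
Why: hydride reduction of the ester to the benzylic alcohol; the diaryl alkyne, aryl chloride and aryl silyl ether are inert to DIBAL-H at or below 0 °C.

**Step 6**
Reactants: 10 4-({2-chloro-6-(hydroxymethyl)-3-[4-(tert-butyldimethylsilyloxy)phenyl]phenyl}ethynyl)phenol
Product: 11 tert-butyl({3-chloro-2-{[4-(tert-butyldimethylsilyloxy)phenyl]ethynyl}-4-[4-(tert-butyldimethylsilyloxy)phenyl]phenyl}methoxy)dimethylsilane (tris-TBS aryl chloride)
Conditions: TBSCl (2.4 equiv), imidazole (4 equiv), DMF, rt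
Reagents that add atoms: tert-butyldimethylsilyl chloride, CC(C)(C)[Si](C)(C)Cl
Why: imidazole-mediated silylation of the phenol and the primary alcohol; masking the benzylic OH prevents base- or Pd-mediated cyclisation onto the ortho alkyne in step 7.

**Step 7**
Reactants: 11 tris-TBS aryl chloride; 2 4,4'-dihydroxybenzophenone N-tosylhydrazone
Product: 14 selaginellin, via diazo compound 12 (not isolated), via tris-TBS quinone methide 13 (not isolated)
Conditions: Pd2(dba)3 (2.5 mol%), XPhos (10 mol%), LiOtBu (4.5 equiv), 1,4-dioxane, 100 °C; then TBAF (4 equiv)/AcOH (5 equiv), THF, 0 °C → rt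
Reagents that add atoms: none
Why: Proposed new method: Bamford–Stevens decomposition of the trilithium salt of 2 gives the electron-rich diazo bis-phenoxide 12, whose former carbonyl carbon is now nucleophilic and attacks the XPhos-ligated aryl–Pd(II)–Cl formed from 11; N2 loss and aryl migration give a triarylmethyl–Pd(II) that has no β-hydrogen and collapses under the para-phenoxide push (equivalently, C–C reductive elimination from the σ-quinone-methidyl–Pd resonance form) to quinone methide 13 and Pd(0), after which buffered fluoride removes the three TBS groups; the closest known reaction types are the Barluenga Pd-catalysed cross-coupling of aryl halides with N-tosylhydrazones and its formate-terminated variant that gives triarylmethanes.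

**Compound list**
1 | 4,4'-dihydroxybenzophenone | O=C(c1ccc(O)cc1)c1ccc(O)cc1 | starting material
2 | 4,4'-dihydroxybenzophenone N-tosylhydrazone | Cc1ccc(cc1)S(=O)(=O)NN=C(c1ccc(O)cc1)c1ccc(O)cc1 | intermediate
3 | methyl 4-bromo-3-chlorobenzoate | COC(=O)c1ccc(Br)c(Cl)c1 | starting material
4 | 4-(tert-butyldimethylsilyloxy)phenylboronic acid | CC(C)(C)[Si](C)(C)Oc1ccc(cc1)B(O)O | starting material
5 | methyl 3-chloro-4-[4-(tert-butyldimethylsilyloxy)phenyl]benzoate | COC(=O)c1ccc(-c2ccc(O[Si](C)(C)C(C)(C)C)cc2)c(Cl)c1 | intermediate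
6 | chloro{2-chloro-6-(methoxycarbonyl)-3-[4-(tert-butyldimethylsilyloxy)phenyl]phenyl}magnesium (LiCl complex, not isolated) | COC(=O)c1ccc(-c2ccc(O[Si](C)(C)C(C)(C)C)cc2)c(Cl)c1[Mg]Cl | intermediate
7 | methyl 3-chloro-2-iodo-4-[4-(tert-butyldimethylsilyloxy)phenyl]benzoate | COC(=O)c1ccc(-c2ccc(O[Si](C)(C)C(C)(C)C)cc2)c(Cl)c1I | intermediate
8 | 4-ethynylphenol | C#Cc1ccc(O)cc1 | starting material
9 | methyl 3-chloro-2-[(4-hydroxyphenyl)ethynyl]-4-[4-(tert-butyldimethylsilyloxy)phenyl]benzoate | COC(=O)c1ccc(-c2ccc(O[Si](C)(C)C(C)(C)C)cc2)c(Cl)c1C#Cc1ccc(O)cc1 | intermediate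
10 | 4-({2-chloro-6-(hydroxymethyl)-3-[4-(tert-butyldimethylsilyloxy)phenyl]phenyl}ethynyl)phenol | OCc1ccc(-c2ccc(O[Si](C)(C)C(C)(C)C)cc2)c(Cl)c1C#Cc1ccc(O)cc1 | intermediate
11 | tert-butyl({3-chloro-2-{[4-(tert-butyldimethylsilyloxy)phenyl]ethynyl}-4-[4-(tert-butyldimethylsilyloxy)phenyl]phenyl}methoxy)dimethylsilane | CC(C)(C)[Si](C)(C)OCc1ccc(-c2ccc(O[Si](C)(C)C(C)(C)C)cc2)c(Cl)c1C#Cc1ccc(O[Si](C)(C)C(C)(C)C)cc1 | intermediate
12 | bis(4-hydroxyphenyl)diazomethane (dilithium bis-phenoxide in the flask, not isolated) | [N-]=[N+]=C(c1ccc(O)cc1)c1ccc(O)cc1 | intermediate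
13 | 4-[{3-[(tert-butyldimethylsilyloxy)methyl]-2-{[4-(tert-butyldimethylsilyloxy)phenyl]ethynyl}-6-[4-(tert-butyldimethylsilyloxy)phenyl]phenyl}(4-hydroxyphenyl)methylidene]cyclohexa-2,5-dien-1-one (lithium phenoxide in the flask, not isolated) | O=C1C=CC(=C(c2ccc(O)cc2)c2c(-c3ccc(O[Si](C)(C)C(C)(C)C)cc3)ccc(CO[Si](C)(C)C(C)(C)C)c2C#Cc2ccc(O[Si](C)(C)C(C)(C)C)cc2)C=C1 | intermediate
14 | selaginellin, 4-[{3-(hydroxymethyl)-2-[(4-hydroxyphenyl)ethynyl]-6-(4-hydroxyphenyl)phenyl}(4-hydroxyphenyl)methylidene]cyclohexa-2,5-dien-1-one | O=C1C=CC(=C(c2ccc(O)cc2)c2c(-c3ccc(O)cc3)ccc(CO)c2C#Cc2ccc(O)cc2)C=C1 | target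

**Totals**
Total step count: 7. Longest linear sequence: 6 (steps 2–7); step 1 is the convergent branch.

**Steps most likely to fail, with fallbacks**

Step 7 is the riskiest. The redox-neutral collapse of the triarylmethyl–palladium to the quinone methide is unprecedented, the chloride is flanked by two ortho substituents, and a 1,4-Pd shift onto the neighbouring aryl ring or insertion of the diaryl alkyne could compete. The fallback sets out from 11 (with 2) and separates C–C bond formation from the redox adjustment. The same Pd/XPhos carbene coupling is run with ammonium formate as hydride donor, which is the established reductive coupling of diaryl N-tosylhydrazones with aryl halides. This gives the leuco triarylmethane 4,4'-({3-[(tert-butyldimethylsilyloxy)methyl]-2-{[4-(tert-butyldimethylsilyloxy)phenyl]ethynyl}-6-[4-(tert-butyldimethylsilyloxy)phenyl]phenyl}methylene)diphenol F1. Oxidation with DDQ (1.05 equiv, CH2Cl2, 0 °C; hydride abstraction from a 4-hydroxytriarylmethane, the classical fuchsone formation) then gives the tris-TBS quinone methide. The fallback comes back to the route at 13, which is desilylated with TBAF/AcOH as in the second stage of step 7.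

Step 3 may give incomplete or unselective magnesiation of the biaryl ester 5. The fallback sets out from 3 and changes the order of bond construction, so that the metalation is done on the smaller, more C–H-acidic bromo ester before the biaryl exists. TMPMgCl·LiCl gives chloro[3-bromo-2-chloro-6-(methoxycarbonyl)phenyl]magnesium F2 (not isolated), and iodine then gives methyl 4-bromo-3-chloro-2-iodobenzoate F3. Sonogashira coupling with 8 at the C–I bond at rt gives methyl 4-bromo-3-chloro-2-[(4-hydroxyphenyl)ethynyl]benzoate F4. Suzuki coupling with 4 at the C–Br bond then comes back to the route at 9.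

Step 4 uses a di-ortho-substituted iodide, and 4-ethynylphenol is prone to Glaser coupling and polymerisation. The fallback sets out from 7 and swaps the roles of the two partners. Sonogashira coupling with ethynyltrimethylsilane gives methyl 3-chloro-4-[4-(tert-butyldimethylsilyloxy)phenyl]-2-[(trimethylsilyl)ethynyl]benzoate F5. AgNO3-catalysed protodesilylation in acetone/H2O, which spares the aryl silyl ether, gives methyl 3-chloro-2-ethynyl-4-[4-(tert-butyldimethylsilyloxy)phenyl]benzoate F6. A second Sonogashira coupling, with stable and cheap 4-iodophenol, comes back to the route at 9.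

**Further compounds**
F1 | step 7 | 4,4'-({3-[(tert-butyldimethylsilyloxy)methyl]-2-{[4-(tert-butyldimethylsilyloxy)phenyl]ethynyl}-6-[4-(tert-butyldimethylsilyloxy)phenyl]phenyl}methylene)diphenol | Oc1ccc(cc1)C(c1ccc(O)cc1)c1c(-c2ccc(O[Si](C)(C)C(C)(C)C)cc2)ccc(CO[Si](C)(C)C(C)(C)C)c1C#Cc1ccc(O[Si](C)(C)C(C)(C)C)cc1
F2 | step 3 | chloro[3-bromo-2-chloro-6-(methoxycarbonyl)phenyl]magnesium | COC(=O)c1ccc(Br)c(Cl)c1[Mg]Cl
F3 | step 3 | methyl 4-bromo-3-chloro-2-iodobenzoate | COC(=O)c1ccc(Br)c(Cl)c1I
F4 | step 3 | methyl 4-bromo-3-chloro-2-[(4-hydroxyphenyl)ethynyl]benzoate | COC(=O)c1ccc(Br)c(Cl)c1C#Cc1ccc(O)cc1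
F5 | step 4 | methyl 3-chloro-4-[4-(tert-butyldimethylsilyloxy)phenyl]-2-[(trimethylsilyl)ethynyl]benzoate | COC(=O)c1ccc(-c2ccc(O[Si](C)(C)C(C)(C)C)cc2)c(Cl)c1C#C[Si](C)(C)C
F6 | step 4 | methyl 3-chloro-2-ethynyl-4-[4-(tert-butyldimethylsilyloxy)phenyl]benzoate | COC(=O)c1ccc(-c2ccc(O[Si](C)(C)C(C)(C)C)cc2)c(Cl)c1C#C
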